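The cyclohexanone ring is numbered as follows. C1 carries the side chain, C2 is CH2, C3 is CHOH, C4 is C(CH3)OH, C5 is C=O and C6 is CH-O-acyl. This ring holds an aldol retron: O3 is beta to the C5 ketone, and C4 is its fully substituted alpha carbon. Everything rests on cutting C3-C4. The key step is a copper hydride reductive aldol cyclisation of an acyclic 2-silyloxy enone aldehyde with one stereocentre (C1). It turns a CH2= terminus into the C4 methyl group, forms the C4=C5 enolate regiospecifically, closes the ring and sets the trans-diaxial C3/C4 diol in one operation. C6 oxygenation, side-chain growth and a biomimetic singlet-oxygen ene reaction follow.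

Key step: step 7

Remark on numbering: in the side chain, C7 is bound to C1 and bears =CH2. C8 is the carbonyl carbon, followed by C9 and C10. C11 bears two CH3 groups and the OOH group.
Assumption: two centres are carried as epimer mixtures because both vanish later. They are the phosphorus-bearing carbon of 9 (lost in step 5) and the carbinol carbon C8 of 18 and 19 (lost in step 13).

Step 1
Reactants: 1 2-bromo-3,3-diethoxyprop-1-ene
Product: 3 2-(3,3-diethoxyprop-1-en-2-yl)-4,4,5,5-tetramethyl-1,3,2-dioxaborolane, via vinyllithium 2 (not isolated)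
Conditions: t-BuLi (2 equiv), Et2O, -78 °C; then i-PrOB(pin), -78 °C to rt; aq. NH4Cl
Reagents that add atoms: 2-isopropoxy-4,4,5,5-tetramethyl-1,3,2-dioxaborolane, CC(C)OB1OC(C)(C)C(C)(C)O1
Why: Bromine-lithium exchange followed by borylation of the vinyllithium with an alkoxyboronate is a standard route to alpha-substituted alkenylboronates, and the acetal is inert to both operations.

Step 2
Reactants: 3 2-(3,3-diethoxyprop-1-en-2-yl)-4,4,5,5-tetramethyl-1,3,2-dioxaborolane; 4 5,6-dihydro-2H-pyran-2-one
Product: 5 (R)-4-(3,3-diethoxyprop-1-en-2-yl)tetrahydro-2H-pyran-2-one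
Conditions: [Rh(OH)((R)-binap)]2 (3 mol % Rh), dioxane/H2O 10:1, 50 °C
Reagents that add atoms: none
Why: In this Hayashi-Miyaura asymmetric 1,4-addition the (R)-BINAP alkenylrhodium species should add to the same face of the unsaturated lactone as aryl- and alkenylboron reagents do, which sets C1 as R (the lactone C=O is the later C5 and the OCH2 the later C3).

Step 3
Reactants: 6 diethyl (hydroxymethyl)phosphonate
Product: 7 diethyl [(tert-butyldimethylsilyloxy)methyl]phosphonate
Conditions: t-BuMe2SiCl, imidazole, CH2Cl2, rt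
Reagents that add atoms: tert-butylchlorodimethylsilane, CC(C)(C)[Si](C)(C)Cl
Why: Imidazole-promoted silylation of a primary alcohol installs the group that later protects O4.

Step 4
Reactants: 7 diethyl [(tert-butyldimethylsilyloxy)methyl]phosphonate; 5 (R)-4-(3,3-diethoxyprop-1-en-2-yl)tetrahydro-2H-pyran-2-one
Product: 9 diethyl [(4R)-1-(tert-butyldimethylsilyloxy)-5-(diethoxymethyl)-4-(2-hydroxyethyl)-2-oxohex-5-en-1-yl]phosphonate (epimers at the phosphorus-bearing carbon), via lithiated phosphonate 8 (not isolated)
Conditions: LiN(i-Pr)2 (2.2 equiv), 7 (2.2 equiv), THF, -78 °C; then 5, -78 to -20 °C; aq. NH4Cl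
Reagents that add atoms: none
Why: This is the acylation of a lithiated phosphonate by a lactone (beta-ketophosphonate synthesis), in which the acidic product is deprotonated at once so that a second addition stops, and C1 is not touched.

Step 5
Reactants: 9 diethyl [(4R)-1-(tert-butyldimethylsilyloxy)-5-(diethoxymethyl)-4-(2-hydroxyethyl)-2-oxohex-5-en-1-yl]phosphonate
Product: 10 (5R)-2-(tert-butyldimethylsilyloxy)-6-(diethoxymethyl)-5-(2-hydroxyethyl)hepta-1,6-dien-3-one
Conditions: 37 % aq. CH2O, K2CO3, THF, 0 °C to rt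
Reagents that add atoms: formaldehyde, C=O
Why: Horner-Wadsworth-Emmons olefination of alpha-silyloxy phosphonates is a known route to silyl enol ethers of 1,2-dicarbonyl compounds, and with formaldehyde it places the enol silane regiospecifically at the terminal position.

Step 6
Reactants: 10 (5R)-2-(tert-butyldimethylsilyloxy)-6-(diethoxymethyl)-5-(2-hydroxyethyl)hepta-1,6-dien-3-one
Product: 11 (3R)-6-(tert-butyldimethylsilyloxy)-3-(3,3-diethoxyprop-1-en-2-yl)-5-oxohept-6-enal
Conditions: Dess-Martin periodinane, CH2Cl2, 0 °C to rt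
Reagents that add atoms: none
Why: Dess-Martin oxidation takes the primary alcohol to the aldehyde under near-neutral conditions that the electron-poor enol silane, the acetal and the alkenes tolerate.

Step 7
Reactants: 11 (3R)-6-(tert-butyldimethylsilyloxy)-3-(3,3-diethoxyprop-1-en-2-yl)-5-oxohept-6-enal
Product: 13 (2S,3R,5R)-2-(tert-butyldimethylsilyloxy)-5-(3,3-diethoxyprop-1-en-2-yl)-2-methyl-3-(triethylsilyloxy)cyclohexan-1-one, via copper aldolate 12 (not isolated)
Conditions: [(Ph3P)CuH]6 (Stryker's reagent, 0.2 equiv = 1.2 equiv hydride), degassed toluene, -40 to 0 °C; then Et3SiCl, imidazole, DMF co-solvent, 0 °C to rt, same flask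
Reagents that add atoms: chlorotriethylsilane, CC[Si](Cl)(CC)CC
Why: Proposed new method: [(Ph3P)CuH]6 transfers hydride to the unsubstituted CH2= terminus of the 2-silyloxy enone, which creates the C4 methyl group and only the C4=C5 copper enolate, and this enolate attacks the tethered C3 aldehyde before Et3SiCl caps the aldolate. The closest known reaction type is the copper hydride reductive aldol cyclisation of enones, enoates and enamides onto ketones and aldehydes, which has not been shown for a 2-silyloxy enone or for an oxygen-bearing fully substituted enolate carbon. The six-membered ring closes in the 6-(enolendo)-exo-trig mode through a chair in which copper bridges the enolate oxygen and the aldehyde oxygen, the topology also met in the Ferrier carbocyclisation of hex-5-enopyranosides. C3 is set by that bridge, which holds the aldehyde oxygen axial, together with the equatorial C1 substituent, so that O3 ends trans to the side chain. C4 is set by the enolate geometry: hydride transfer to the s-cis enone, dipole repulsion between O-Cu and the non-chelating OTBS group and allylic strain against C6 all place CH3 cis to O-Cu, so CH3 becomes equatorial and OTBS axial, anti to O3. The step needs 1,4-reduction to be faster than attack on the aldehyde and on the 1,1-disubstituted alkene, which the terminal conjugated CH2= acceptor and the unimolecular capture of the enolate secure.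

Step 8
Reactants: 13 (2S,3R,5R)-2-(tert-butyldimethylsilyloxy)-5-(3,3-diethoxyprop-1-en-2-yl)-2-methyl-3-(triethylsilyloxy)cyclohexan-1-one
Product: 15 (2S,3R,5S,6S)-2-(tert-butyldimethylsilyloxy)-5-(3,3-diethoxyprop-1-en-2-yl)-6-hydroxy-2-methyl-3-(triethylsilyloxy)cyclohexan-1-one, via potassium enolate 14 (not isolated)
Conditions: KN(SiMe3)2, THF, -78 °C; then 2-(phenylsulfonyl)-3-phenyloxaziridine, -78 °C; aq. NH4Cl
Reagents that add atoms: 2-(phenylsulfonyl)-3-phenyloxaziridine, O=S(=O)(c1ccccc1)N1OC1c1ccccc1
Why: In this Davis oxidation only one enolate is possible because C4 is fully substituted, and the oxaziridine should approach C6 anti to the neighbouring C1 substituent and away from the axial C4-OTBS group, which gives the equatorial alcohol trans to the side chain without touching the alkenes.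

Step 9
Reactants: 15 (2S,3R,5S,6S)-2-(tert-butyldimethylsilyloxy)-5-(3,3-diethoxyprop-1-en-2-yl)-6-hydroxy-2-methyl-3-(triethylsilyloxy)cyclohexan-1-one
Product: 16 C6 isovalerate of 15 (1S,3R,4S,6S in the ring numbering of the overview)
Conditions: isovaleryl chloride, pyridine, DMAP (cat.), CH2Cl2, 0 °C to rt
Reagents that add atoms: 3-methylbutanoyl chloride, CC(C)CC(=O)Cl
Why: DMAP-catalysed acylation meets only one free hydroxyl group, and it retains the C6 configuration because no C-O bond is broken.

Step 10
Reactants: 16 C6 isovalerate of 15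
Product: 17 diol enal with the target ring (1S,3R,4S,6S) and a 3-oxoprop-1-en-2-yl group on C1
Conditions: 48 % aq. HF, MeCN, 0 °C to rt
Reagents that add atoms: water, O
Why: Acidic fluoride desilylation and acetal hydrolysis run in one operation, and the acidic medium avoids the retro-aldol ring opening that a basic fluoride source could start at the freed C3 alkoxide.

Step 11
Reactants: 17 diol enal
Product: 18 homoallylic alcohol with the target ring and a 3-hydroxyhexa-1,5-dien-2-yl group on C1 (C8 epimers)
Conditions: allylB(pin), CH2Cl2, rt; then H2O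
Reagents that add atoms: allylboronic acid pinacol ester, C=CCB1OC(C)(C)C(C)(C)O1
Why: Allylboration through a cyclic Zimmerman-Traxler transition state is neutral and selective for the aldehyde over the ketone, the ester and the free hydroxyl groups, and the uncontrolled carbinol centre C8 is erased in step 13.

Step 12
Reactants: 18 homoallylic alcohol
Product: 19 prenyl carbinol with the target ring and a 3-hydroxy-6-methylhepta-1,5-dien-2-yl group on C1 (C8 epimers)
Conditions: second-generation Grubbs catalyst RuCl2(=CHPh)(PCy3)(SIMes) (5 mol %), 2-methylbut-2-ene (excess), CH2Cl2, 40 °C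
Reagents that add atoms: 2-methylbut-2-ene, CC=C(C)C
Why: Olefin cross-metathesis with 2-methylbut-2-ene is the known way to turn an allyl into a prenyl group, while the hindered 1,1-disubstituted C7 alkene should stay inert and free hydroxyl groups are tolerated.

Step 13
Reactants: 19 prenyl carbinol
Product: 20 beta,gamma-unsaturated ketone with the target ring and a 6-methyl-3-oxohepta-1,5-dien-2-yl group on C1
Conditions: activated MnO2 (excess), CH2Cl2, rt; used at once
Reagents that add atoms: none
Why: MnO2 oxidises only the allylic C8 alcohol and leaves the saturated C3 and tertiary C4 hydroxyl groups, and its neutrality should keep the C10=C11 alkene out of conjugation.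

Step 14
Reactants: 20 beta,gamma-unsaturated ketone
Product: 21 CNP0239240.1 (target)
Conditions: O2, tetraphenylporphyrin (cat.), visible light, CH2Cl2, -20 °C
Reagents that add atoms: dioxygen, O=O
Why: In this Schenck ene reaction singlet oxygen attacks only the electron-rich trisubstituted alkene, and with the electron-withdrawing carbonyl at the allylic position it should bond at the remote tertiary C11 and abstract an activated C9 hydrogen, which gives the conjugated E-enone hydroperoxide and touches no stereocentre.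

Compound list
1 | 2-bromo-3,3-diethoxyprop-1-ene | C=C(Br)C(OCC)OCC | starting material
2 | (3,3-diethoxyprop-1-en-2-yl)lithium | [Li]C(=C)C(OCC)OCC | intermediate
3 | 2-(3,3-diethoxyprop-1-en-2-yl)-4,4,5,5-tetramethyl-1,3,2-dioxaborolane | C=C(B1OC(C)(C)C(C)(C)O1)C(OCC)OCC | intermediate
4 | 5,6-dihydro-2H-pyran-2-one | O=C1C=CCCO1 | starting material
5 | (R)-4-(3,3-diethoxyprop-1-en-2-yl)tetrahydro-2H-pyran-2-one | O=C1C[C@H](C(=C)C(OCC)OCC)CCO1 | intermediate
6 | diethyl (hydroxymethyl)phosphonate | OCP(=O)(OCC)OCC | starting material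
7 | diethyl [(tert-butyldimethylsilyloxy)methyl]phosphonate | CC(C)(C)[Si](C)(C)OCP(=O)(OCC)OCC | intermediate
8 | lithiated phosphonate 7 | [Li]C(O[Si](C)(C)C(C)(C)C)P(=O)(OCC)OCC | intermediate
9 | beta-ketophosphonate, R at C1, epimers at the phosphorus-bearing carbon | OCC[C@H](CC(=O)C(O[Si](C)(C)C(C)(C)C)P(=O)(OCC)OCC)C(=C)C(OCC)OCC | intermediate
10 | (5R)-2-(tert-butyldimethylsilyloxy)-6-(diethoxymethyl)-5-(2-hydroxyethyl)hepta-1,6-dien-3-one | OCC[C@H](CC(=O)C(=C)O[Si](C)(C)C(C)(C)C)C(=C)C(OCC)OCC | intermediate
11 | (3R)-6-(tert-butyldimethylsilyloxy)-3-(3,3-diethoxyprop-1-en-2-yl)-5-oxohept-6-enal | O=CC[C@H](CC(=O)C(=C)O[Si](C)(C)C(C)(C)C)C(=C)C(OCC)OCC | intermediate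
12 | monovalent copper aldolate of the cyclised ketone (phosphine ligands omitted) | C=C(C(OCC)OCC)[C@@H]1C[C@@H](O[Cu])[C@](C)(O[Si](C)(C)C(C)(C)C)C(=O)C1 | intermediate
13 | (2S,3R,5R)-2-(tert-butyldimethylsilyloxy)-5-(3,3-diethoxyprop-1-en-2-yl)-2-methyl-3-(triethylsilyloxy)cyclohexan-1-one | C=C(C(OCC)OCC)[C@@H]1C[C@@H](O[Si](CC)(CC)CC)[C@](C)(O[Si](C)(C)C(C)(C)C)C(=O)C1 | intermediate
14 | potassium C5=C6 enolate of 13 | C=C(C(OCC)OCC)[C@@H]1C[C@@H](O[Si](CC)(CC)CC)[C@](C)(O[Si](C)(C)C(C)(C)C)C([O-])=C1.[K+] | intermediate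
15 | (2S,3R,5S,6S)-2-(tert-butyldimethylsilyloxy)-5-(3,3-diethoxyprop-1-en-2-yl)-6-hydroxy-2-methyl-3-(triethylsilyloxy)cyclohexan-1-one | C=C(C(OCC)OCC)[C@@H]1C[C@@H](O[Si](CC)(CC)CC)[C@](C)(O[Si](C)(C)C(C)(C)C)C(=O)[C@H]1O | intermediate
16 | C6 isovalerate of 15 | C=C(C(OCC)OCC)[C@@H]1C[C@@H](O[Si](CC)(CC)CC)[C@](C)(O[Si](C)(C)C(C)(C)C)C(=O)[C@H]1OC(=O)CC(C)C | intermediate
17 | diol enal, target ring with 3-oxoprop-1-en-2-yl on C1 | C=C(C=O)[C@@H]1C[C@@H](O)[C@](C)(O)C(=O)[C@H]1OC(=O)CC(C)C | intermediate
18 | homoallylic alcohol, target ring with 3-hydroxyhexa-1,5-dien-2-yl on C1, C8 epimers | C=CCC(O)C(=C)[C@@H]1C[C@@H](O)[C@](C)(O)C(=O)[C@H]1OC(=O)CC(C)C | intermediate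
19 | prenyl carbinol, target ring with 3-hydroxy-6-methylhepta-1,5-dien-2-yl on C1, C8 epimers | CC(C)=CCC(O)C(=C)[C@@H]1C[C@@H](O)[C@](C)(O)C(=O)[C@H]1OC(=O)CC(C)C | intermediate
20 | beta,gamma-unsaturated ketone, target ring with 6-methyl-3-oxohepta-1,5-dien-2-yl on C1 | CC(C)=CCC(=O)C(=C)[C@@H]1C[C@@H](O)[C@](C)(O)C(=O)[C@H]1OC(=O)CC(C)C | intermediate
21 | CNP0239240.1, (1S,3R,4S,6S) ring with (E)-6-hydroperoxy-6-methyl-3-oxohepta-1,4-dien-2-yl on C1 | C=C(C(=O)/C=C/C(C)(C)OO)[C@@H]1C[C@@H](O)[C@](C)(O)C(=O)[C@H]1OC(=O)CC(C)C | target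

Total step count: 14. Longest linear sequence: 13 steps (steps 1, 2 and 4 to 14).

Steps most likely to fail

**Step 7.**
- Risk:
  - The copper enolate may be protonated or silylated before it cyclises.
  - Hydride may reach the aldehyde first.
  - Closure may run through an open transition state, with loss of diastereocontrol.
- The fallback uses known chemistry only, sets out from 5 and comes back at 17. It still closes the ring at C3-C4, now as a C=C bond.
- Isopropenylmagnesium bromide (THF, -78 °C) opens 5 to the isopropenyl ketone alcohol F1.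
- Dess-Martin oxidation gives the keto aldehyde F2.
- Ph3P=CH2 (1 equiv, -78 °C) methylenates only the aldehyde and gives the triene F3.
- Ring-closing metathesis with the second-generation Grubbs catalyst gives the 2-methylcyclohexenone F4.
- LiN(i-Pr)2 followed by the oxaziridine of step 8 gives the trans C6 alcohol F5.
- Isovaleryl chloride then gives the enone ester F6.
- Luche reduction (NaBH4, CeCl3·7H2O, MeOH, -78 °C) gives the equatorial allylic alcohol F7, whose C5 hydroxyl is cis to the C1 substituent.
- VO(acac)2 with t-BuOOH delivers oxygen syn to that hydroxyl and gives the epoxy alcohol F8.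
- Dess-Martin oxidation gives the epoxy ketone F9.
- Dilute aqueous HClO4 in THF opens the epoxide at C3 with inversion (trans-diaxial opening) and hydrolyses the acetal, which gives 17.

**Step 4.**
- Risk:
  - The hindered alpha-silyloxy carbanion may deprotonate the lactone instead of adding to it.
  - The silyl group may migrate.
- The fallback sets out from 5 and comes back at 17. It brings in C4 as an alpha-metalated enol ether in one step, without an olefination.
- tert-Butyl vinyl ether with t-BuLi (THF, -78 to 0 °C) gives 1-(tert-butoxy)vinyllithium F10.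
- F10 opens 5 to the tert-butoxy enone alcohol F11.
- The operations of steps 6 to 9 are then run on this series. They give in turn the tert-butoxy keto aldehyde F12, the cyclised triethylsilyl ether F13, the C6 alcohol F14 and the tert-butyl ether isovalerate F15.
- CF3CO2H in wet CH2Cl2 removes the tert-butyl ether, the silyl ether and the acetal together and gives 17.

**Step 2.**
- Risk:
  - Protodeboronation of the hindered alkenylboronate may outrun transmetalation.
  - The facial selectivity may erode.
- The fallback sets out from 1 and comes back at 5. It replaces catalyst control by auxiliary control on an acyclic acceptor.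
- Magnesium in THF turns 1 into the alkenyl Grignard reagent F16.
- (S)-4-Phenyloxazolidin-2-one is N-acylated with (E)-5-(tert-butyldimethylsilyloxy)pent-2-enoyl chloride to give the enoyl oxazolidinone F17.
- F16 with CuBr·SMe2 adds to the magnesium-chelated s-cis form of F17 from the face opposite to the phenyl group and gives the conjugate adduct F18 (R at C1).
- Bu4NF frees the primary alkoxide, which closes onto the imide carbonyl and gives 5.

Further compounds
F1 | step 7 | isopropenyl ketone alcohol, (5R)-6-(diethoxymethyl)-5-(2-hydroxyethyl)-2-methylhepta-1,6-dien-3-one | OCC[C@H](CC(=O)C(C)=C)C(=C)C(OCC)OCC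
F2 | step 7 | keto aldehyde, (3R)-3-(3,3-diethoxyprop-1-en-2-yl)-6-methyl-5-oxohept-6-enal | O=CC[C@H](CC(=O)C(C)=C)C(=C)C(OCC)OCC
F3 | step 7 | triene, (5R)-5-allyl-6-(diethoxymethyl)-2-methylhepta-1,6-dien-3-one | C=CC[C@H](CC(=O)C(C)=C)C(=C)C(OCC)OCC
F4 | step 7 | 2-methylcyclohexenone, (R)-5-(3,3-diethoxyprop-1-en-2-yl)-2-methylcyclohex-2-en-1-one | C=C(C(OCC)OCC)[C@@H]1CC=C(C)C(=O)C1
F5 | step 7 | trans C6 alcohol of F4 | C=C(C(OCC)OCC)[C@@H]1CC=C(C)C(=O)[C@H]1O
F6 | step 7 | enone ester, C6 isovalerate of F5 | C=C(C(OCC)OCC)[C@@H]1CC=C(C)C(=O)[C@H]1OC(=O)CC(C)C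
F7 | step 7 | equatorial allylic alcohol, C5 hydroxyl cis to the C1 substituent | C=C(C(OCC)OCC)[C@@H]1CC=C(C)[C@H](O)[C@H]1OC(=O)CC(C)C
F8 | step 7 | epoxy alcohol, C3-C4 epoxide syn to the C5 hydroxyl | C=C(C(OCC)OCC)[C@@H]1C[C@@H]2O[C@]2(C)[C@H](O)[C@H]1OC(=O)CC(C)C
F9 | step 7 | epoxy ketone, C3-C4 epoxide cis to the C1 substituent | C=C(C(OCC)OCC)[C@@H]1C[C@@H]2O[C@]2(C)C(=O)[C@H]1OC(=O)CC(C)C
F10 | step 4 | 1-(tert-butoxy)vinyllithium | [Li]C(=C)OC(C)(C)C
F11 | step 4 | tert-butoxy enone alcohol, tert-butyl analogue of 10 | OCC[C@H](CC(=O)C(=C)OC(C)(C)C)C(=C)C(OCC)OCC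
F12 | step 4 | tert-butoxy keto aldehyde, tert-butyl analogue of 11 | O=CC[C@H](CC(=O)C(=C)OC(C)(C)C)C(=C)C(OCC)OCC
F13 | step 4 | cyclised triethylsilyl ether, tert-butyl analogue of 13 | C=C(C(OCC)OCC)[C@@H]1C[C@@H](O[Si](CC)(CC)CC)[C@](C)(OC(C)(C)C)C(=O)C1
F14 | step 4 | C6 alcohol, tert-butyl analogue of 15 | C=C(C(OCC)OCC)[C@@H]1C[C@@H](O[Si](CC)(CC)CC)[C@](C)(OC(C)(C)C)C(=O)[C@H]1O
F15 | step 4 | tert-butyl ether isovalerate, tert-butyl analogue of 16 | C=C(C(OCC)OCC)[C@@H]1C[C@@H](O[Si](CC)(CC)CC)[C@](C)(OC(C)(C)C)C(=O)[C@H]1OC(=O)CC(C)C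
F16 | step 2 | alkenyl Grignard reagent, (3,3-diethoxyprop-1-en-2-yl)magnesium bromide | C=C([Mg]Br)C(OCC)OCC
F17 | step 2 | enoyl oxazolidinone, (S)-3-[(E)-5-(tert-butyldimethylsilyloxy)pent-2-enoyl]-4-phenyloxazolidin-2-one | O=C1OC[C@H](c2ccccc2)N1C(=O)/C=C/CCO[Si](C)(C)C(C)(C)C
F18 | step 2 | conjugate adduct, R at C1 | O=C1OC[C@H](c2ccccc2)N1C(=O)C[C@@H](CCO[Si](C)(C)C(C)(C)C)C(=C)C(OCC)OCC
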